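## Retrosynthetic overview
1. Target ⇐ its bis-silyl ether; a mild fluoride desilylation comes last, with C3 already set.
2. Key disconnection C3–C1': racemic 3-bromochroman-4-one (C3 reacting as an enolonium-type electrophile) plus a ring B arylzinc; an enantioconvergent Ni/pybox coupling sets 3S.
3. Bromoketone ⇐ enol-silane bromination ⇐ Stille prenylation at C6 ⇐ O-silylated 6-bromo-7-hydroxychroman-4-one.
4. Chromanone ⇐ 4-bromoresorcinol + 3-chloropropionic acid; arylzinc ⇐ 4-bromo-2,5-dimethoxybenzaldehyde (Dakin-type oxidation, silylation).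
5. Ring order: rings A and B are bought as arenes; the pyranone ring C is closed in step 1; no ring is formed later.

Assumption: the target is the 3S enantiomer (CIP order at C3: C4 > C2 > C1' > H). The sense of induction of the nickel catalyst on a cyclic bromoketone is not known in advance, so step 7 is written with the (S,S) ligand; the (R,R) ligand is used instead if the first run gives the 3R product (chiral HPLC, ECD).

## Route

Step 1
Reactants: 1 4-bromoresorcinol; 2 3-chloropropionic acid
Product: 4 6-bromo-7-hydroxychroman-4-one, via chloroketone 3 (not isolated)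
Conditions: CF3SO3H (3 equiv), 80 °C, 1 h; then 2 M NaOH, 0 °C to rt; then HCl to pH 3
Reagents that add atoms: none
Why: Friedel–Crafts acylation in CF3SO3H occurs at the only unhindered doubly activated position of 1 (ortho to one OH, para to the other), and in base the ortho-phenoxide closes ring C by intramolecular displacement of chloride (Williamson-type, or E1cB then oxa-Michael), which places Br at C6 next to the free 7-OH.

Step 2
Reactants: 4 6-bromo-7-hydroxychroman-4-one
Product: 5 6-bromo-7-(tert-butyldimethylsilyloxy)chroman-4-one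
Conditions: TBSCl, imidazole, DMF, rt
Reagents that add atoms: tert-butyldimethylsilyl chloride, CC(C)(C)[Si](C)(C)Cl
Why: Standard imidazole-promoted silylation of the acidic 7-phenol; the TBS ether masks the proton that would quench the base in step 4 and the arylzinc in step 7.

Step 3
Reactants: 5 6-bromo-7-(tert-butyldimethylsilyloxy)chroman-4-one; 6 tributyl(3-methylbut-2-en-1-yl)stannane
Product: 7 7-(tert-butyldimethylsilyloxy)-6-(3-methylbut-2-en-1-yl)chroman-4-one
Conditions: Pd(PPh3)4 (5 mol %), degassed toluene, 100 °C
Reagents that add atoms: none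
Why: Stille coupling: zerovalent palladium inserts into the aryl C–Br bond, the prenylstannane transmetalates, and reductive elimination at the unsubstituted allyl terminus gives the linear prenyl arene under neutral conditions that spare ketone and silyl ether.

Step 4
Reactants: 7 7-(tert-butyldimethylsilyloxy)-6-(3-methylbut-2-en-1-yl)chroman-4-one
Product: 9 rac-3-bromo-7-(tert-butyldimethylsilyloxy)-6-(3-methylbut-2-en-1-yl)chroman-4-one, via trimethylsilyl enol ether 8 (not isolated)
Conditions: LiN(SiMe3)2 (1.1 equiv), Me3SiCl (1.2 equiv), THF, −78 °C; then NBS (1.0 equiv), THF, −78 °C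
Reagents that add atoms: N-bromosuccinimide, O=C1CCC(=O)N1Br; chlorotrimethylsilane, C[Si](C)(C)Cl (its silyl group is carried only by 8)
Why: Kinetic enolisation with in situ silylation gives the trimethylsilyl enol ether, which at −78 °C takes up Br+ from NBS far faster than the trisubstituted prenyl alkene or the acyl-deactivated arene does (α-bromination of an enol silane); the product is deliberately racemic because step 7 is stereoconvergent.

Step 5
Reactants: 10 4-bromo-2,5-dimethoxybenzaldehyde
Product: 12 4-bromo-2,5-dimethoxyphenol, via aryl formate 11 (not isolated)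
Conditions: mCPBA, CH2Cl2, 0 °C to rt; then KOH, MeOH/H2O, 0 °C
Reagents that add atoms: meta-chloroperoxybenzoic acid, OOC(=O)c1cccc(Cl)c1
Why: Baeyer–Villiger oxidation of an electron-rich benzaldehyde (Dakin-type): the aryl group migrates to oxygen in the Criegee adduct and the resulting formate is saponified in the same flask.

Step 6
Reactants: 12 4-bromo-2,5-dimethoxyphenol
Product: 13 (4-bromo-2,5-dimethoxyphenoxy)(tert-butyl)dimethylsilane
Conditions: TBSCl, imidazole, DMF, rt
Reagents that add atoms: tert-butyldimethylsilyl chloride, CC(C)(C)[Si](C)(C)Cl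
Why: Imidazole-promoted silylation of the phenol so that the aryl bromide can be turned into an organometallic reagent.

Step 7
Reactants: 9 rac-3-bromo-7-(tert-butyldimethylsilyloxy)-6-(3-methylbut-2-en-1-yl)chroman-4-one; 13 (4-bromo-2,5-dimethoxyphenoxy)(tert-butyl)dimethylsilane
Product: 16 (3S)-7-(tert-butyldimethylsilyloxy)-3-[4-(tert-butyldimethylsilyloxy)-2,5-dimethoxyphenyl]-6-(3-methylbut-2-en-1-yl)chroman-4-one, via arylmagnesium bromide 14 (not isolated), via arylzinc iodide 15 (not isolated)
Conditions: 13 (1.4 equiv), Mg, THF, 40 °C; ZnI2, THF, 0 °C; then 9, NiCl2·DME (5 mol %), (S,S)-Ph-pybox (6.5 mol %), DME/THF, −30 °C; quench with pH 7 phosphate buffer at −30 °C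
Reagents that add atoms: magnesium, [Mg]; zinc iodide, I[Zn]I (their atoms are carried only by 14 and 15)
Why: Proposed new method: a stereoconvergent nickel/pybox Negishi α-arylation, established for acyclic racemic α-bromoketones, is extended here to a cyclic 3-bromochromanone and an ortho-methoxy arylzinc; monovalent nickel abstracts bromine from either enantiomer of 9 to give one planar α-keto radical (C3 thus acts as an enolonium equivalent toward the aryl nucleophile), the chiral aryl–nickel complex captures it, and reductive elimination from trivalent nickel forms C3–C1' and sets 3S under catalyst control, while −30 °C and the non-basic zinc reagent keep the new enolisable centre from racemising; closest known reaction type: enantioconvergent Ni-catalysed Negishi arylation of racemic secondary α-bromoketones.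

Step 8
Reactants: 16 (3S)-7-(tert-butyldimethylsilyloxy)-3-[4-(tert-butyldimethylsilyloxy)-2,5-dimethoxyphenyl]-6-(3-methylbut-2-en-1-yl)chroman-4-one
Product: 17 (3S)-7-hydroxy-3-(4-hydroxy-2,5-dimethoxyphenyl)-6-(3-methylbut-2-en-1-yl)chroman-4-one
Conditions: HF·pyridine, excess pyridine, THF, 0 °C to rt
Reagents that add atoms: none
Why: Fluoride-driven desilylation (formation of the strong Si–F bond) under weakly acidic buffered conditions never generates a phenoxide or enolate, so the C3 centre set in step 7 is not epimerised and the acid-sensitive prenyl group is left alone.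

## Compound list
1 | 4-bromoresorcinol (4-bromobenzene-1,3-diol) | Oc1ccc(Br)c(O)c1 | starting material
2 | 3-chloropropionic acid | OC(=O)CCCl | starting material
3 | 1-(5-bromo-2,4-dihydroxyphenyl)-3-chloropropan-1-one | O=C(CCCl)c1cc(Br)c(O)cc1O | intermediate
4 | 6-bromo-7-hydroxychroman-4-one | O=C1CCOc2cc(O)c(Br)cc12 | intermediate
5 | 6-bromo-7-(tert-butyldimethylsilyloxy)chroman-4-one | O=C1CCOc2cc(O[Si](C)(C)C(C)(C)C)c(Br)cc12 | intermediate
6 | tributyl(3-methylbut-2-en-1-yl)stannane | CCCC[Sn](CCCC)(CCCC)CC=C(C)C | starting material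
7 | 7-(tert-butyldimethylsilyloxy)-6-(3-methylbut-2-en-1-yl)chroman-4-one | O=C1CCOc2cc(O[Si](C)(C)C(C)(C)C)c(CC=C(C)C)cc12 | intermediate
8 | 7-(tert-butyldimethylsilyloxy)-6-(3-methylbut-2-en-1-yl)-4-(trimethylsilyloxy)-2H-chromene | C[Si](C)(C)OC1=CCOc2cc(O[Si](C)(C)C(C)(C)C)c(CC=C(C)C)cc12 | intermediate
9 | rac-3-bromo-7-(tert-butyldimethylsilyloxy)-6-(3-methylbut-2-en-1-yl)chroman-4-one (racemate) | O=C1C(Br)COc2cc(O[Si](C)(C)C(C)(C)C)c(CC=C(C)C)cc12 | intermediate
10 | 4-bromo-2,5-dimethoxybenzaldehyde | COc1cc(Br)c(OC)cc1C=O | starting material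
11 | 4-bromo-2,5-dimethoxyphenyl formate | COc1cc(Br)c(OC)cc1OC=O | intermediate
12 | 4-bromo-2,5-dimethoxyphenol | COc1cc(Br)c(OC)cc1O | intermediate
13 | (4-bromo-2,5-dimethoxyphenoxy)(tert-butyl)dimethylsilane | COc1cc(Br)c(OC)cc1O[Si](C)(C)C(C)(C)C | intermediate
14 | [4-(tert-butyldimethylsilyloxy)-2,5-dimethoxyphenyl]magnesium bromide | COc1cc([Mg]Br)c(OC)cc1O[Si](C)(C)C(C)(C)C | intermediate
15 | [4-(tert-butyldimethylsilyloxy)-2,5-dimethoxyphenyl]zinc iodide | COc1cc([Zn]I)c(OC)cc1O[Si](C)(C)C(C)(C)C | intermediate
16 | (3S)-7-(tert-butyldimethylsilyloxy)-3-[4-(tert-butyldimethylsilyloxy)-2,5-dimethoxyphenyl]-6-(3-methylbut-2-en-1-yl)chroman-4-one | COc1cc([C@H]2COc3cc(O[Si](C)(C)C(C)(C)C)c(CC=C(C)C)cc3C2=O)c(OC)cc1O[Si](C)(C)C(C)(C)C | intermediate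
17 | (3S)-7-hydroxy-3-(4-hydroxy-2,5-dimethoxyphenyl)-6-(3-methylbut-2-en-1-yl)chroman-4-one | COc1cc([C@H]2COc3cc(O)c(CC=C(C)C)cc3C2=O)c(OC)cc1O | target

## Count and risks
Total steps: 8. Longest linear sequence: 6 (steps 1, 2, 3, 4, 7, 8); the ring B branch (steps 5, 6) joins at step 7.

The three steps most likely to fail:

**Step 7 (enantioconvergent arylation).** There is no precedent for a cyclic bromoketone or an ortho-methoxy arylzinc in this coupling. Possible outcomes are low ee, reduction back to 7, HBr loss to the chromone, or erosion of ee through the axial, well-aligned C3–H. The fallback sets out from 9 and 13 and comes back at 16. It keeps the same C3–C1' coupling of 9 with arylzinc 15 but no longer asks it for stereocontrol. The coupling is run with NiCl2·DME and achiral 4,4'-di-tert-butyl-2,2'-bipyridine at 0 °C to rt to give the racemic bis-silyl isoflavanone F1. F1 is then reduced by asymmetric transfer hydrogenation under dynamic kinetic resolution (RuCl[(S,S)-TsDPEN](p-cymene), HCO2H/Et3N, EtOAc, 40 °C). C3 epimerises through the enol while one enantiomer is reduced, giving the cis-(3S,4S)-isoflavan-4-ol F2; the catalyst antipode is predicted from the usual aryl-ketone model and confirmed by experiment. Oxidation of F2 with Dess–Martin periodinane/NaHCO3 (CH2Cl2, 0 °C) leaves the now fixed C3 untouched and rejoins the route at 16.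

**Step 4 (α-bromination next to a prenyl group).** NBS may also attack the trisubstituted alkene, and the bromoketone can lose HBr on handling. The fallback sets out from 5 and comes back at 9, and it postpones the trisubstituted alkene until after the bromination. Stille coupling of 5 with allyltributylstannane (Pd(PPh3)4, toluene, 100 °C) gives 6-allyl-7-(tert-butyldimethylsilyloxy)chroman-4-one F3. Enolisation and silylation as in step 4 give the trimethylsilyl enol ether F4. NBS at −78 °C then gives the racemic 6-allyl-3-bromo ketone F5; the monosubstituted alkene is far less nucleophilic than a prenyl group. Cross-metathesis of F5 with excess 2-methylbut-2-ene (second-generation Grubbs catalyst, CH2Cl2, 40 °C) turns allyl into prenyl and arrives at 9.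

**Step 3 (Stille prenylation).** Oxidative addition into the hindered, electron-rich ortho-silyloxy aryl bromide may be slow, and some branched 1,1-dimethylallyl isomer may form. The fallback sets out from 5 and comes back at 7, and it swaps the roles of the two partners. Miyaura borylation of 5 (B2pin2, Pd(dppf)Cl2, KOAc, dioxane, 80 °C) gives the pinacol boronate F6. Allyl–aryl Suzuki coupling of F6 with prenyl bromide (Pd(dppf)Cl2, anhydrous K3PO4, THF, 50 °C) then gives 7; the aryl group is delivered to the unsubstituted terminus of the π-prenyl–palladium intermediate.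

## Further compounds
F1 | step 7 | rac-7-(tert-butyldimethylsilyloxy)-3-[4-(tert-butyldimethylsilyloxy)-2,5-dimethoxyphenyl]-6-(3-methylbut-2-en-1-yl)chroman-4-one (racemate) | COc1cc(C2COc3cc(O[Si](C)(C)C(C)(C)C)c(CC=C(C)C)cc3C2=O)c(OC)cc1O[Si](C)(C)C(C)(C)C
F2 | step 7 | (3S,4S)-cis-7-(tert-butyldimethylsilyloxy)-3-[4-(tert-butyldimethylsilyloxy)-2,5-dimethoxyphenyl]-6-(3-methylbut-2-en-1-yl)chroman-4-ol | COc1cc([C@H]2COc3cc(O[Si](C)(C)C(C)(C)C)c(CC=C(C)C)cc3[C@H]2O)c(OC)cc1O[Si](C)(C)C(C)(C)C
F3 | step 4 | 6-allyl-7-(tert-butyldimethylsilyloxy)chroman-4-one | O=C1CCOc2cc(O[Si](C)(C)C(C)(C)C)c(CC=C)cc12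
F4 | step 4 | 6-allyl-7-(tert-butyldimethylsilyloxy)-4-(trimethylsilyloxy)-2H-chromene | C[Si](C)(C)OC1=CCOc2cc(O[Si](C)(C)C(C)(C)C)c(CC=C)cc12
F5 | step 4 | rac-6-allyl-3-bromo-7-(tert-butyldimethylsilyloxy)chroman-4-one (racemate) | O=C1C(Br)COc2cc(O[Si](C)(C)C(C)(C)C)c(CC=C)cc12
F6 | step 3 | 7-(tert-butyldimethylsilyloxy)-6-(4,4,5,5-tetramethyl-1,3,2-dioxaborolan-2-yl)chroman-4-one | O=C1CCOc2cc(O[Si](C)(C)C(C)(C)C)c(B3OC(C)(C)C(C)(C)O3)cc12
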